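The O1–C2H2 unit of ring C is read as an aryl methyl ether that has lost one hydrogen. C3, flanked by the C4 carbonyl and ring B, is read as a donor/acceptor carbene carbon. Everything therefore rests on the C2–C3 disconnection. A chiral dirhodium catalyst turns an open α-aryl-α-diazoketone into the isoflavanone by enantioselective 1,6-C–H insertion into the ortho methoxy group of ring A. This closes ring C and sets C3 under neutral conditions in one operation. The precursor is a tris-TBS 2-methoxy diazo-deoxybenzoin that already bears the prenyl and geranyl chains. It is assembled by palladium-catalysed arylation of a terminal diazoketone with an aryl iodide.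

Key step: step 7

Remark on numbering: isoflavanone numbering is used (O1, C2, C3, C4, C4a, C5–C8, C8a; ring B C1'–C6'). At C3 the priorities are C4 > C2 > C1' > H, so the target is (3R).
Assumption: the sense of induction of Rh2(S-PTAD)4 (tetrakis[(S)-(1-adamantyl)(N-phthalimido)acetato]dirhodium) on this substrate is taken by analogy. If the (S)-catalyst favours (3S), the mirror-image Rh2(R-PTAD)4 is used in the same way.

Step 1
Reactants: 1 2',4'-dihydroxy-6'-methoxyacetophenone; 2 prenyl bromide (1-bromo-3-methylbut-2-ene)
Product: 3 1-[2,4-dihydroxy-6-methoxy-3-(3-methylbut-2-en-1-yl)phenyl]ethanone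
Conditions: KOH, H2O, 0 °C to rt; chromatography to remove the 5-prenyl and O-prenyl isomers
Reagents that add atoms: none
Why: This is a nuclear C-prenylation (phenoxide C-alkylation) of a phloroacetophenone-type phenoxide, in which water solvates the oxygens and steers the allylic bromide to carbon, and C3 should be the preferred site because it lies ortho to both phenoxide oxygens and belongs to the enol-like C3=C4 bond fixed by chelation of the 2-OH to the acetyl group.

Step 2
Reactants: 3 1-[2,4-dihydroxy-6-methoxy-3-prenylphenyl]ethanone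
Product: 4 1-[2,4-bis(tert-butyldimethylsilyloxy)-6-methoxy-3-prenylphenyl]ethanone
Conditions: TBSOTf (2.4 equiv), 2,6-lutidine, CH2Cl2, −78 to 0 °C
Reagents that add atoms: tert-butyldimethylsilyl triflate CC(C)(C)[Si](C)(C)OS(=O)(=O)C(F)(F)F
Why: Silyl ether formation with the highly electrophilic triflate overcomes the hydrogen bond and crowding at the 2-OH, the hindered base buffers the acid-sensitive prenyl group and disfavours enol silylation, and TBS is chosen because it has no C–H bond next to oxygen that could compete in step 7.

Step 3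
Reactants: 4 1-[2,4-bis(TBSO)-6-methoxy-3-prenylphenyl]ethanone
Product: 6 2-diazo-1-[2,4-bis(TBSO)-6-methoxy-3-prenylphenyl]ethanone, via trifluoroacetyl diketone 5 (not isolated)
Conditions: LiN(SiMe3)2, THF, −78 °C; CF3CO2CH2CF3, −78 °C; crude 5, then p-ABSA, Et3N, MeCN, rt
Reagents that add atoms: 4-acetamidobenzenesulfonyl azide (p-ABSA) CC(=O)Nc1ccc(cc1)S(=O)(=O)N=[N+]=[N-]; 2,2,2-trifluoroethyl trifluoroacetate O=C(OCC(F)(F)F)C(F)(F)F (its CF3CO group stays in 5 only)
Why: This is a detrifluoroacetylative Regitz-type diazo transfer, in which kinetic deprotonation at −78 °C (cold enough to hold back O-to-O silyl migration from the ortho OTBS group) and Claisen-type C-trifluoroacetylation activate the methyl group, after which the sulfonyl azide transfers N2 under mild amine base with loss of the trifluoroacetyl group.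

Step 4
Reactants: 7 4-iodophenol; 8 geranyl bromide ((2E)-1-bromo-3,7-dimethylocta-2,6-diene)
Product: 9 2-[(2E)-3,7-dimethylocta-2,6-dien-1-yl]-4-iodophenol
Conditions: NaH, toluene, 0 °C; then 8, rt
Reagents that add atoms: none
Why: This is an ortho-C-allylation of an O-sodiated phenol in a non-polar solvent, where the tight ion pair delivers the primary allylic carbon of 8 to the ortho position by direct displacement, so the linear chain and its E geometry are kept while iodine blocks the para position.

Step 5
Reactants: 9 2-geranyl-4-iodophenol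
Product: 10 tert-butyl{2-[(2E)-3,7-dimethylocta-2,6-dien-1-yl]-4-iodophenoxy}dimethylsilane
Conditions: TBSCl, imidazole, DMF, rt
Reagents that add atoms: tert-butyldimethylsilyl chloride CC(C)(C)[Si](C)(C)Cl
Why: Imidazole-promoted silyl ether formation on an unchelated phenol installs the same protecting group as on ring A, so that one final operation removes all three.

Step 6
Reactants: 6 2-diazo-1-[2,4-bis(TBSO)-6-methoxy-3-prenylphenyl]ethanone; 10 TBS ether of 2-geranyl-4-iodophenol
Product: 11 2-diazo-1-[2,4-bis(TBSO)-6-methoxy-3-prenylphenyl]-2-[4-(TBSO)-3-geranylphenyl]ethanone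
Conditions: Pd(PPh3)4 (5 mol %), Ag2CO3 (0.5 equiv), Et3N, toluene, rt, dark
Reagents that add atoms: none
Why: This is a palladium-catalysed C–H arylation of an acyldiazomethane with retention of the diazo group (oxidative addition of the aryl iodide to zerovalent palladium, silver- and amine-assisted palladation of the diazo carbon, reductive elimination at room temperature), under which no ketone enolate forms, so no silyl migration occurs, and the trisubstituted alkenes stay out of Heck chemistry.

Step 7
Reactants: 11 tris-TBS α-aryl-α-diazoketone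
Product: 13 (3R)-5,7-bis(TBSO)-3-[4-(TBSO)-3-geranylphenyl]-6-prenylchroman-4-one, via rhodium carbene 12 (not isolated)
Conditions: Rh2(S-PTAD)4 (1 mol %), 4 Å MS, hexanes, slow addition of 11, 23–40 °C
Reagents that add atoms: none
Why: Loss of N2 from 11 at an axial site of the divalent-rhodium dimer gives the donor/acceptor carbene 12, whose electrophilic carbon (future C3) takes up a C–H bond of the ortho OCH3 group through a concerted, asynchronous three-centre transition state whose hydride-transfer character is stabilised by O1. The closest known reactions are chiral dirhodium carboxylate catalysed 1,6-C–H insertions of o-alkoxyaryl α-diazoketones to chroman-4-ones, intramolecular insertions of α-aryl-α-diazoketones, and enantioselective insertions of donor/acceptor carbenes into methyl ethers, where the carbene carbon is likewise the only new stereocentre. Ring C closes as a six-membered ring by 1,6-insertion (C3, C4, C4a, C8a, O1, C2), and the usually preferred 1,5-mode has no C–H bond to use because the fifth atom is O1. C3 is set by catalyst control, since the phthalimido/adamantyl walls leave one face of the carbene open with ring B lying in the pocket, and C2 and H add to that same face without any enol or enolate being involved. The step needs site selectivity, which the substrate secures in three ways: O5 carries TBS (no C–H bond within a six-membered transition state, poorly nucleophilic oxygen); the C6 prenyl and proximal geranyl alkenes could reach C3 only through impossible meta-bridged small rings and the distal geranyl alkene only through a ten-membered ring; and bulky donor/acceptor carbenes react poorly with trisubstituted alkenes, while slow addition suppresses bimolecular paths. Oxonium ylide formation at O1 is reversible and methyl is a poor migrating group, so that channel should drain back into insertion.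

Step 8
Reactants: 13 (3R)-tris-TBS isoflavanone
Product: 14 (3R)-5,7-dihydroxy-3-{3-[(2E)-3,7-dimethylocta-2,6-dien-1-yl]-4-hydroxyphenyl}-6-(3-methylbut-2-en-1-yl)chroman-4-one (CNP0165005.1)
Conditions: Bu4NF/AcOH (1:1, 3.5 equiv), THF, 0 °C; work-up at pH 6–7
Reagents that add atoms: none
Why: Fluoride-induced cleavage of the aryl silyl ethers is buffered with acetic acid, so each phenoxide is protonated as it forms and the medium stays too weakly basic to enolise the C4 ketone and too weakly acidic to cyclise the prenyl or geranyl groups onto the neighbouring phenols, which leaves (3R) untouched.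

Compound list
1 | 2',4'-dihydroxy-6'-methoxyacetophenone | CC(=O)c1c(O)cc(O)cc1OC | starting material
2 | prenyl bromide | CC(C)=CCBr | starting material
3 | 1-[2,4-dihydroxy-6-methoxy-3-prenylphenyl]ethanone | CC(=O)c1c(O)c(CC=C(C)C)c(O)cc1OC | intermediate
4 | 1-[2,4-bis(TBSO)-6-methoxy-3-prenylphenyl]ethanone | CC(=O)c1c(O[Si](C)(C)C(C)(C)C)c(CC=C(C)C)c(O[Si](C)(C)C(C)(C)C)cc1OC | intermediate
5 | 1-[2,4-bis(TBSO)-6-methoxy-3-prenylphenyl]-4,4,4-trifluorobutane-1,3-dione (not isolated) | FC(F)(F)C(=O)CC(=O)c1c(O[Si](C)(C)C(C)(C)C)c(CC=C(C)C)c(O[Si](C)(C)C(C)(C)C)cc1OC | intermediate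
6 | 2-diazo-1-[2,4-bis(TBSO)-6-methoxy-3-prenylphenyl]ethanone | [N-]=[N+]=CC(=O)c1c(O[Si](C)(C)C(C)(C)C)c(CC=C(C)C)c(O[Si](C)(C)C(C)(C)C)cc1OC | intermediate
7 | 4-iodophenol | Oc1ccc(I)cc1 | starting material
8 | geranyl bromide, (E) | CC(C)=CCC/C(C)=C/CBr | starting material
9 | 2-[(2E)-3,7-dimethylocta-2,6-dien-1-yl]-4-iodophenol | CC(C)=CCC/C(C)=C/Cc1cc(I)ccc1O | intermediate
10 | TBS ether of 9 | CC(C)=CCC/C(C)=C/Cc1cc(I)ccc1O[Si](C)(C)C(C)(C)C | intermediate
11 | 2-diazo-1-[2,4-bis(TBSO)-6-methoxy-3-prenylphenyl]-2-[4-(TBSO)-3-geranylphenyl]ethanone | CC(C)=CCC/C(C)=C/Cc1cc(C(=[N+]=[N-])C(=O)c2c(OC)cc(O[Si](C)(C)C(C)(C)C)c(CC=C(C)C)c2O[Si](C)(C)C(C)(C)C)ccc1O[Si](C)(C)C(C)(C)C | intermediate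
12 | rhodium-bound donor/acceptor carbene from 11, drawn without the metal (not isolated) | CC(C)=CCC/C(C)=C/Cc1cc([C]C(=O)c2c(OC)cc(O[Si](C)(C)C(C)(C)C)c(CC=C(C)C)c2O[Si](C)(C)C(C)(C)C)ccc1O[Si](C)(C)C(C)(C)C | intermediate
13 | (3R)-5,7-bis(TBSO)-3-[4-(TBSO)-3-geranylphenyl]-6-prenylchroman-4-one | CC(C)=CCC/C(C)=C/Cc1cc([C@@H]2COc3cc(O[Si](C)(C)C(C)(C)C)c(CC=C(C)C)c(O[Si](C)(C)C(C)(C)C)c3C2=O)ccc1O[Si](C)(C)C(C)(C)C | intermediate
14 | (3R)-5,7-dihydroxy-3-(3-geranyl-4-hydroxyphenyl)-6-prenylchroman-4-one | CC(C)=CCC/C(C)=C/Cc1cc([C@@H]2COc3cc(O)c(CC=C(C)C)c(O)c3C2=O)ccc1O | target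

Total step count: 8. Longest linear sequence: 6 (steps 1, 2, 3, 6, 7, 8).

Steps most likely to fail

Step 7. Facial selectivity at the carbene carbon may be poor, or part of the carbene may be diverted by attack of an ether oxygen. The fallback separates ring closure from stereocontrol; it sets out from 11 and comes back at 13. The achiral, insertion-selective Rh2(esp)2 in CH2Cl2 closes the same C2–C3 bond to give the racemic tris-TBS isoflavanone F1. Soft enolisation (TMSOTf, Et3N, CH2Cl2, 0 °C) then gives the 4-(trimethylsilyloxy)isoflav-3-ene F2. Chiral Brønsted acid catalysed enantioselective protonation of this silyl enol ether returns 13 (BINOL-derived N-triflyl thiophosphoramide, phenol as stoichiometric proton source, toluene, rt).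

Step 1. Alkylation at C5 or at O4, or over-alkylation, may compete with attack at C3. The fallback replaces phenoxide alkylation by directed metalation on a symmetric arene; it sets out from prenyl bromide 2 and comes back at 3.
- Commercial 5-methoxyresorcinol F3 is converted (MOMCl, iPr2NEt, CH2Cl2) into 1-methoxy-3,5-bis(methoxymethoxy)benzene F4.
- Directed ortho-lithiation between the two MOM ethers (n-BuLi, THF, 0 °C) and alkylation with 2 gives the symmetric 5-methoxy-1,3-bis(methoxymethoxy)-2-prenylbenzene F5.
- The two remaining ring positions of F5 are equivalent, so a second lithiation (n-BuLi, TMEDA) and acylation with N-methoxy-N-methylacetamide can give only the bis-MOM acetophenone F6.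
- HCl in MeOH at rt liberates 3.

Step 6. The diazo group may lose N2 at palladium (carbene formation and migratory insertion) instead of undergoing C–H arylation, and oxidative addition of the electron-rich iodide may be slow. The fallback builds the carbon skeleton first and introduces the diazo group last; it sets out from 4 (with 10) and comes back at 11. Buchwald–Hartwig-type ketone α-arylation of 4 with 10 (Pd2(dba)3, XPhos, K3PO4, toluene, 80 °C) gives the tris-TBS deoxybenzoin F7. Regitz diazo transfer (p-ABSA, DBU, MeCN, 0 °C) then gives 11, and steps 3 and 6 are no longer needed.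

Further compounds
F1 | step 7 | racemic 5,7-bis(TBSO)-3-[4-(TBSO)-3-geranylphenyl]-6-prenylchroman-4-one | CC(C)=CCC/C(C)=C/Cc1cc(C2COc3cc(O[Si](C)(C)C(C)(C)C)c(CC=C(C)C)c(O[Si](C)(C)C(C)(C)C)c3C2=O)ccc1O[Si](C)(C)C(C)(C)C
F2 | step 7 | 5,7-bis(TBSO)-3-[4-(TBSO)-3-geranylphenyl]-6-prenyl-4-(trimethylsilyloxy)-2H-chromene | CC(C)=CCC/C(C)=C/Cc1cc(C2=C(O[Si](C)(C)C)c3c(O[Si](C)(C)C(C)(C)C)c(CC=C(C)C)c(O[Si](C)(C)C(C)(C)C)cc3OC2)ccc1O[Si](C)(C)C(C)(C)C
F3 | step 1 | 5-methoxyresorcinol (commercial) | COc1cc(O)cc(O)c1
F4 | step 1 | 1-methoxy-3,5-bis(methoxymethoxy)benzene | COCOc1cc(OC)cc(OCOC)c1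
F5 | step 1 | 5-methoxy-1,3-bis(methoxymethoxy)-2-prenylbenzene | COCOc1cc(OC)cc(OCOC)c1CC=C(C)C
F6 | step 1 | 1-[6-methoxy-2,4-bis(methoxymethoxy)-3-prenylphenyl]ethanone | CC(=O)c1c(OC)cc(OCOC)c(CC=C(C)C)c1OCOC
F7 | step 6 | 1-[2,4-bis(TBSO)-6-methoxy-3-prenylphenyl]-2-[4-(TBSO)-3-geranylphenyl]ethanone | CC(C)=CCC/C(C)=C/Cc1cc(CC(=O)c2c(OC)cc(O[Si](C)(C)C(C)(C)C)c(CC=C(C)C)c2O[Si](C)(C)C(C)(C)C)ccc1O[Si](C)(C)C(C)(C)C
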